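In this vessel every substrate molecule stands at a fork: partner takes it, or it changes hand through the achiral form.

- Saturday's: left-handed substrate 0.050 M; right-handed substrate 0.050 M; partner 2.2 equiv; the very flask that is asked about, followed so far
- flask: left-handed substrate 0.050 M; partner 2.20 equiv; right-handed substrate 0.050 M; time 20 h

- Saturday's (time / h: left-handed substrate / %, right-handed substrate / %): 0.500: 30.2, 38.0; 1.00: 23.4, 29.5; 1.50: 18.2, 23.8; 2.50: 15.2, 16.9; 3.00: 12.2, 14.9; 4.00: 10.0, 12.0

(scatter of a reading: 0.5 percentage points)

- part of the left-handed substrate and right-handed substrate charged together that has reacted at 20 h
- excess of left-handed product over right-handed product in the product at 20 h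
- excess of right-handed substrate over left-handed substrate among what is left of the two at 20 h

- partner is single-handed; left-handed substrate and right-handed substrate are mirror images of each other, charged as a racemate, each of them at the stated concentration
- what was read earlier has a scatter of 0.5 percentage points, one standard deviation
- what has gone into achiral form counts as reacted
- an excess is the difference of the two amounts in percent of their sum
- an excess is below zero if the other one leads
- the handed part of partner does not stay in what it makes, so the products of the two hands are mirror images too

Take the gap between right-handed and left-handed substrate, and divide it by what has gone from the two: 24.5% at 0.500 h, 13.0% at 1.00 h. The gap itself shrinks from 7.8 percentage points to 2 points at 4.00 h, so read the hands as mixing. Now count what mixing does: a molecule moved from the right hand to the left before partner takes it adds to the product difference but not to the gap, and achiral form counts among what has gone, so the ratio at 0.500 h is a floor under the product excess at that moment, the floor excess. Call the excess of left over right among molecules taken by partner while the two hands stand equal the fork excess. Assume both hands react first-order in [partner]; then [partner] cancels at the fork. While mixing keeps the hands level, the product excess stays at the fork excess: this is dynamic kinetic resolution.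

Your forecast reads 93% reacted, product excess 20% and substrate excess 6%, with “product excess stays near the instantaneous value”. Keep that rule, and I keep your other two figures. But I put the product excess above the floor excess of 24.5%, and so above your figure, though that floor is itself a reading, and each reading in it carries a scatter of 0.5 points.

The flask at 20 h gives 95.2% reacted, product excess 46.1% and substrate excess 1.22%.

    partner + left-handed substrate → left-handed product (k = 0.00343 L mol⁻¹ s⁻¹)
    partner → decomposed reagent (k = 8.62 × 10⁻⁷ s⁻¹)
    partner ⇌ dormant form (K = 0.589, k = 9.81 × 10⁻⁶ s⁻¹)
    partner + right-handed substrate → right-handed product (k = 0.00110 L mol⁻¹ s⁻¹)
    right-handed substrate ⇌ achiral form (K = 0.0910, k = 7.23 × 10⁻⁴ s⁻¹)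
    left-handed substrate ⇌ achiral form (K = 0.0910, k = 7.23 × 10⁻⁴ s⁻¹)

At the start, right-handed substrate goes to right-handed product at 0.17 of its forward rate into achiral form, and that forward step alone has a half-life of 0.27 h, shorter than 20 h. This flask's product excess stands at 45.5% after 5.00 h and 46.1% at 20 h, above the floor excess of 24.5%.

Now take the flask with 0.550 equiv of partner: [partner] cancels at the fork, so the reckoning again gives a floor of 24.5%. That flask computes to a product excess of 50.2%, with 30.0% reacted.

(The numbers in the tables stem from a simulated flask for an exercise.)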